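**Target:** (2S)-5,7-dihydroxy-6-[(3R,4S)-7-hydroxy-3-(3-hydroxy-2,4-dimethoxyphenyl)-3,4-dihydro-2H-chromen-4-yl]-2-(4-hydroxyphenyl)-2,3-dihydro-4H-chromen-4-one. This is a 3,4-trans isoflavan (3R,4S) joined through C4 to C6 of (2S)-naringenin.

## Retrosynthetic overview

1. The last bond made is C4(isoflavan)–C6(naringenin): the target opens to (2S)-naringenin and the C4 para-quinone methide of the 7,3'-dihydroxy-2',4'-dimethoxyisoflavan, the species an isoflavanol dehydratase would form. Racemic isoflavan-4-ol is used, and C3 and C4 are both set in this one step by a chiral phosphoric acid.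
2. The isoflavan-4-ol comes from the isoflavone by hydrogenation and hydride reduction (parallel to isoflavone reductase and vestitone reductase), with loss of both benzyl groups.
3. Ring C of the isoflavone comes from a 2'-hydroxychalcone by oxidative 1,2-aryl shift and ring closure with loss of methanol (parallel to isoflavone synthase and 2-hydroxyisoflavanone dehydratase).
4. The chalcone comes from 4'-benzyloxy-2'-hydroxyacetophenone and 3-benzyloxy-2,4-dimethoxybenzaldehyde, the latter in two steps from syringol.
5. Ring order: only ring C of the isoflavonoid half is built; rings A and B and the whole flavanone are bought.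

Assumption: (2S)-naringenin is bought as the single enantiomer (natural (−)-naringenin, ee checked by chiral HPLC before use), and the sense of induction of the chiral acid in step 6, which cannot be predicted, is fixed in a first small run with both antipodes.

## Route

Step 1
Reactants: 1 2,6-dimethoxyphenol (syringol)
Product: 2 2-(benzyloxy)-1,3-dimethoxybenzene
Conditions: BnBr (1.1 equiv), K2CO3 (1.5 equiv), acetone, reflux, 12 h
Reagents that add atoms: benzyl bromide, BrCc1ccccc1
Why: Williamson ether synthesis; the acidic phenol is alkylated cleanly, and the benzyl group masks the oxidation-prone phenol until step 5.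

Step 2
Reactants: 2 2-(benzyloxy)-1,3-dimethoxybenzene
Product: 3 3-(benzyloxy)-2,4-dimethoxybenzaldehyde
Conditions: POCl3 (1.5 equiv), DMF, 0 °C then 80 °C, 6 h; then ice/H2O
Reagents that add atoms: N,N-dimethylformamide, CN(C)C=O; water, O
Why: Vilsmeier–Haack formylation; the ring position ortho to one OMe and para to the other is by far the most activated, as in the formylation of 1,2,3-trimethoxybenzene to 2,3,4-trimethoxybenzaldehyde.

Step 3
Reactants: 3 3-(benzyloxy)-2,4-dimethoxybenzaldehyde; 4 1-[4-(benzyloxy)-2-hydroxyphenyl]ethan-1-one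
Product: 5 (E)-1-[4-(benzyloxy)-2-hydroxyphenyl]-3-[3-(benzyloxy)-2,4-dimethoxyphenyl]prop-2-en-1-one
Conditions: KOH (4 equiv, 50% aq.), EtOH, rt, 36 h; then aq. HCl
Reagents that add atoms: none
Why: Claisen–Schmidt (crossed aldol) condensation of a methyl ketone with a non-enolisable aldehyde gives the E-2'-hydroxychalcone, the chemical counterpart of the chalcone that chalcone synthase makes.

Step 4
Reactants: 5 (E)-1-[4-(benzyloxy)-2-hydroxyphenyl]-3-[3-(benzyloxy)-2,4-dimethoxyphenyl]prop-2-en-1-one
Product: 7 7-(benzyloxy)-3-[3-(benzyloxy)-2,4-dimethoxyphenyl]-4H-chromen-4-one, via racemic beta-keto dimethyl acetal 6 (not isolated)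
Conditions: Tl(NO3)3·3H2O (1.2 equiv), MeOH/CH(OMe)3 1:1, rt, 4 h; then 10% aq. HCl, MeOH, 60 °C, 3 h
Reagents that add atoms: none
Why: Oxidative 1,2-aryl migration of a 2'-hydroxychalcone with thallium trinitrate (the classical biomimetic isoflavone synthesis): oxythallation of the enone, shift of the electron-rich ring B from C-beta to C-alpha as thallium leaves as TlNO3 (monovalent thallium), and capture by methanol give acetal 6; acid then closes ring C through the 2'-OH and eliminates methanol, mirroring isoflavone synthase and 2-hydroxyisoflavanone dehydratase, and the stereocentre of 6 disappears in 7.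

Step 5
Reactants: 7 7-(benzyloxy)-3-[3-(benzyloxy)-2,4-dimethoxyphenyl]-4H-chromen-4-one
Product: 9 rac-3-(3-hydroxy-2,4-dimethoxyphenyl)-3,4-dihydro-2H-chromene-4,7-diol (cis/trans mixture), via racemic isoflavanone 8 (not isolated)
Conditions: H2 (1 atm), 10% Pd/C, THF/MeOH 1:1, rt, 12 h; filter; then NaBH4 (4 equiv), 0 °C to rt, 4 h; aq. NH4Cl; crude product used at once
Reagents that add atoms: none
Why: Heterogeneous hydrogenation (hydrogenolysis of both aryl benzyl ethers and saturation of the chromone C2=C3 bond) followed by borohydride reduction of the ketone, parallel to isoflavone reductase and vestitone reductase; C3 and C4 are left uncontrolled on purpose because both are erased and reset in step 6.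

Step 6
Reactants: 9 rac-3-(3-hydroxy-2,4-dimethoxyphenyl)-3,4-dihydro-2H-chromene-4,7-diol (cis/trans mixture); 10 (2S)-naringenin, (2S)-5,7-dihydroxy-2-(4-hydroxyphenyl)-2,3-dihydro-4H-chromen-4-one
Product: 13 (2S)-5,7-dihydroxy-6-[(3R,4S)-7-hydroxy-3-(3-hydroxy-2,4-dimethoxyphenyl)-3,4-dihydro-2H-chromen-4-yl]-2-(4-hydroxyphenyl)-2,3-dihydro-4H-chromen-4-one, via isoflav-3-ene 11 (not isolated), via (3R)-para-quinone methide 12 (not isolated)
Conditions: TRIP (10 mol%, whichever enantiomer leads to the 3R,4S product), 10 (3 equiv), 4 Å MS, PhCF3/EtOAc 3:1, 40 °C, 24–48 h; Sephadex LH-20, then C18 HPLC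
Reagents that add atoms: none
Why: Proposed new method: the acid ionises every stereoisomer of 9 to the C4 para-quinone methide (the intermediate of isoflavanol dehydratase/pterocarpan synthase), which loses H-3 to give achiral isoflav-3-ene 11 and is re-formed from it by protonation, so C3 epimerises in the flask; ring A of 10 (C6, ortho to the 7-OH that is hydrogen-bonded to the P=O of the acid) adds 1,6 to the ion-paired quinone methide anti to the C3 aryl group, which fixes 3,4-trans, and the chiral anion makes this addition fast only for the (3R) quinone methide 12, so C3 (R) and C4 (S) are set together by dynamic kinetic resolution in a Friedel–Crafts alkylation while C2'' (S) comes unchanged from 10; the closest known chemistry is the chiral phosphoric acid catalysed asymmetric 1,6-addition of phenols and indoles to para-quinone methides generated in situ from para-hydroxybenzyl alcohols, the acid-catalysed protonation of hydroxystyrenes to quinone methides, and the trans-selective coupling of flavan-4-yl cations with phloroglucinol-type rings in procyanidin synthesis.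

## Compound list

1 | 2,6-dimethoxyphenol (syringol) | COc1cccc(OC)c1O | starting material
2 | 2-(benzyloxy)-1,3-dimethoxybenzene | COc1cccc(OC)c1OCc1ccccc1 | intermediate
3 | 3-(benzyloxy)-2,4-dimethoxybenzaldehyde | COc1ccc(C=O)c(OC)c1OCc1ccccc1 | intermediate
4 | 1-[4-(benzyloxy)-2-hydroxyphenyl]ethan-1-one | CC(=O)c1ccc(OCc2ccccc2)cc1O | starting material
5 | (E)-1-[4-(benzyloxy)-2-hydroxyphenyl]-3-[3-(benzyloxy)-2,4-dimethoxyphenyl]prop-2-en-1-one | COc1ccc(/C=C/C(=O)c2ccc(OCc3ccccc3)cc2O)c(OC)c1OCc1ccccc1 | intermediate
6 | rac-1-[4-(benzyloxy)-2-hydroxyphenyl]-2-[3-(benzyloxy)-2,4-dimethoxyphenyl]-3,3-dimethoxypropan-1-one (not isolated) | COc1ccc(C(C(OC)OC)C(=O)c2ccc(OCc3ccccc3)cc2O)c(OC)c1OCc1ccccc1 | intermediate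
7 | 7-(benzyloxy)-3-[3-(benzyloxy)-2,4-dimethoxyphenyl]-4H-chromen-4-one | COc1ccc(-c2coc3cc(OCc4ccccc4)ccc3c2=O)c(OC)c1OCc1ccccc1 | intermediate
8 | rac-7-hydroxy-3-(3-hydroxy-2,4-dimethoxyphenyl)-2,3-dihydro-4H-chromen-4-one (not isolated) | COc1ccc(C2COc3cc(O)ccc3C2=O)c(OC)c1O | intermediate
9 | rac-3-(3-hydroxy-2,4-dimethoxyphenyl)-3,4-dihydro-2H-chromene-4,7-diol (cis/trans mixture, no stereodescriptors) | COc1ccc(C2COc3cc(O)ccc3C2O)c(OC)c1O | intermediate
10 | (2S)-naringenin, (2S)-5,7-dihydroxy-2-(4-hydroxyphenyl)-2,3-dihydro-4H-chromen-4-one | O=C1C[C@@H](c2ccc(O)cc2)Oc2cc(O)cc(O)c12 | starting material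
11 | 3-(3-hydroxy-2,4-dimethoxyphenyl)-2H-chromen-7-ol (isoflav-3-ene, not isolated) | COc1ccc(C2=Cc3ccc(O)cc3OC2)c(OC)c1O | intermediate
12 | (3R)-3-(3-hydroxy-2,4-dimethoxyphenyl)-2,3-dihydro-7H-chromen-7-one (para-quinone methide, not isolated; its 3S antipode returns through 11) | COc1ccc([C@@H]2COC3=CC(=O)C=CC3=C2)c(OC)c1O | intermediate
13 | (2S)-5,7-dihydroxy-6-[(3R,4S)-7-hydroxy-3-(3-hydroxy-2,4-dimethoxyphenyl)-3,4-dihydro-2H-chromen-4-yl]-2-(4-hydroxyphenyl)-2,3-dihydro-4H-chromen-4-one | COc1ccc([C@@H]2COc3cc(O)ccc3[C@H]2c2c(O)cc3c(c2O)C(=O)C[C@@H](c2ccc(O)cc2)O3)c(OC)c1O | target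

## Step count and risks

Total step count: 6. Longest linear sequence: 6 steps (1 → 2 → 3 → 5 → 7 → 9 → 13).

**Most likely to fail, 1: step 6.**
- The chiral acid may discriminate poorly between the (3R) and (3S) quinone methides. The floor is then a 1:1 mixture of the (3R,4S,2''S) and (3S,4R,2''S) trans products. These are diastereomers because 10 is enantiopure, so HPLC still delivers 13 as a single stereoisomer at half yield.
- Attack through C8 of 10 will compete with C6. The 8-linked regioisomer is removed on C18.
- Protonation of 11 at C4 (cation at C3, stabilised by ring B) and self-alkylation of ring A of 9 are loss channels. The excess of 10 is meant to suppress them.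
- Fallback, setting out from 7 and coming back at 13: asymmetric transfer hydrogenation of 7 with RuCl(p-cymene)[(R,R)-TsDPEN] (2 mol%) in HCO2H/Et3N 5:2 and EtOAc at 40 °C reduces C2=C3 and then C4=O with dynamic kinetic resolution at C3. This gives cis-configured (3R,4R)-7-(benzyloxy)-3-[3-(benzyloxy)-2,4-dimethoxyphenyl]-3,4-dihydro-2H-chromen-4-ol F1. Brief neutral hydrogenolysis (H2, Pd/C, EtOAc) gives (3R,4R)-3-(3-hydroxy-2,4-dimethoxyphenyl)-3,4-dihydro-2H-chromene-4,7-diol F2. F2 is then coupled with 10 (5 equiv) using diphenyl phosphate (5 mol%) in EtOAc at 0 °C. This acid is too weak to re-protonate 11, so any 11 formed is a loss and not a racemisation path. C3 is carried through from the reduction, and C4 is set trans by anti attack on 12, giving 13.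

**Most likely to fail, 2: step 5.**
- The phenolate of 8 is a poor hydride acceptor, so the borohydride stage may stall.
- Diol 9 is a sensitive para-hydroxybenzylic alcohol and can dehydrate to 11 or oligomerise on handling. Dehydrated material is tolerated, because 11 enters step 6 on the same pathway.
- Fallback, setting out from 7 and coming back at 9: reverse the order. NaBH4 in THF/EtOH at rt reduces the benzyl-protected isoflavone (1,4- then 1,2-reduction) to rac-7-(benzyloxy)-3-[3-(benzyloxy)-2,4-dimethoxyphenyl]-3,4-dihydro-2H-chromen-4-ol F3 (cis/trans mixture). Short neutral hydrogenolysis (H2 1 atm, Pd/C, EtOAc) then cleaves the two aryl benzyl ethers faster than the benzylic C–O bond and gives 9.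

**Most likely to fail, 3: step 4.**
- Trivalent thallium may attack the electron-rich ring B, or the aryl shift may give low yield.
- Fallback, setting out from 5 and coming back at 7: first close ring C as in the biosynthesis (NaOAc, EtOH, reflux; oxa-Michael) to rac-7-(benzyloxy)-2-[3-(benzyloxy)-2,4-dimethoxyphenyl]-2,3-dihydro-4H-chromen-4-one F4. Then carry out the oxidative 2,3-aryl shift of this flavanone with the trivalent iodine reagent PhI(OH)OTs in MeCN at reflux, which gives 7 directly.

## Further compounds

F1 | step 6 | (3R,4R)-7-(benzyloxy)-3-[3-(benzyloxy)-2,4-dimethoxyphenyl]-3,4-dihydro-2H-chromen-4-ol | COc1ccc([C@@H]2COc3cc(OCc4ccccc4)ccc3[C@@H]2O)c(OC)c1OCc1ccccc1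
F2 | step 6 | (3R,4R)-3-(3-hydroxy-2,4-dimethoxyphenyl)-3,4-dihydro-2H-chromene-4,7-diol | COc1ccc([C@@H]2COc3cc(O)ccc3[C@@H]2O)c(OC)c1O
F3 | step 5 | rac-7-(benzyloxy)-3-[3-(benzyloxy)-2,4-dimethoxyphenyl]-3,4-dihydro-2H-chromen-4-ol (cis/trans mixture) | COc1ccc(C2COc3cc(OCc4ccccc4)ccc3C2O)c(OC)c1OCc1ccccc1
F4 | step 4 | rac-7-(benzyloxy)-2-[3-(benzyloxy)-2,4-dimethoxyphenyl]-2,3-dihydro-4H-chromen-4-one | COc1ccc(C2CC(=O)c3ccc(OCc4ccccc4)cc3O2)c(OC)c1OCc1ccccc1
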